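## Retrosynthetic overview

- The target comes from its penta-allyl derivative by one Pd-mediated global deallylation.
- Key disconnection: the aryl enol ether C8–O4′ bond. It is made by Ag2O oxidative cross-coupling of an allyl-protected (R)-rosmarinate (free caffeoyl catechol) with an allyl 4-hydroxycinnamate. The phenol ring of the cinnamate is dearomatized to a p-quinone methide, trapped as a 1,4-benzodioxane, and reopened by base to the (Z)-enol ether.
- The protected rosmarinate comes from 3,4-dihydroxybenzaldehyde, Meldrum's acid and tri-O-allyl (R)-danshensu (decarboxylative Knoevenagel; stereocentre from the chiral pool).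
- The cinnamate partner comes from 3,4-dihydroxybenzaldehyde (dianion 3-O-allylation, then Knoevenagel–Doebner).
- Rings: all three benzene rings are bought (the aldehyde twice, danshensu once). The only ring formed is the transient 1,4-dioxane ring of the benzodioxane, closed and reopened inside the key step.

Assumption: commercial sodium danshensu is the natural (R)-enantiomer in high ee; the quinone methide and benzodioxane intermediates form as stereoisomer mixtures whose new stereocentres are erased in the same step.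

## Route

Step 1
Reactants: 1 3,4-dihydroxybenzaldehyde
Product: 2 3-(allyloxy)-4-hydroxybenzaldehyde
Conditions: NaH (2.2 equiv), DMSO, rt, 1 h; allyl bromide (1.0 equiv), rt, 4 h; aq. HCl work-up
Reagents that add atoms: allyl bromide (C=CCBr)
Why: In the dianion the 3-phenoxide, which is not conjugated to the formyl group, is the more nucleophilic oxygen, so one equivalent of allyl bromide gives the 3-O-allyl ether (regioselective Williamson etherification via the catecholate dianion).

Step 2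
Reactants: 2 3-(allyloxy)-4-hydroxybenzaldehyde; 3 Meldrum's acid
Product: 5 allyl (2E)-3-[3-(allyloxy)-4-hydroxyphenyl]prop-2-enoate, via allyl hydrogen malonate 4 (not isolated)
Conditions: 3 (1.2 equiv), allyl alcohol (1.3 equiv), toluene, 100 °C, 4 h; then 2, pyridine, piperidine (0.2 equiv), 60 °C, 12 h
Reagents that add atoms: allyl alcohol (C=CCO)
Why: Alcoholysis of Meldrum's acid gives the malonic half-ester, which undergoes Knoevenagel–Doebner condensation with the aldehyde and loses CO2 to give the (E)-cinnamate, the free phenol being tolerated.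

Step 3
Reactants: 6 sodium (2R)-3-(3,4-dihydroxyphenyl)-2-hydroxypropanoate (sodium danshensu)
Product: 7 allyl (2R)-3-[3,4-bis(allyloxy)phenyl]-2-hydroxypropanoate
Conditions: allyl bromide (3.3 equiv), K2CO3 (2.2 equiv), DMF, rt, 16 h
Reagents that add atoms: allyl bromide (C=CCBr)
Why: The carboxylate and both phenoxides are O-alkylated under carbonate conditions (Williamson etherification and carboxylate alkylation) while the secondary alcohol and the chiral-pool (R) stereocentre are untouched.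

Step 4
Reactants: 7 allyl (2R)-3-[3,4-bis(allyloxy)phenyl]-2-hydroxypropanoate; 3 Meldrum's acid; 1 3,4-dihydroxybenzaldehyde
Product: 9 allyl (2R)-3-[3,4-bis(allyloxy)phenyl]-2-{[(2E)-3-(3,4-dihydroxyphenyl)prop-2-enoyl]oxy}propanoate, via malonate half-ester 8 (not isolated)
Conditions: 7, 3 (1.0 equiv), toluene, 100 °C, 5 h; then 1 (1.1 equiv), pyridine, piperidine (0.2 equiv), 55 °C, 16 h
Reagents that add atoms: none
Why: Acylation of the secondary alcohol by Meldrum's acid followed by Knoevenagel–Doebner condensation with the unprotected aldehyde builds the (E)-caffeoyl ester without touching the (R) stereocentre and leaves free the catechol needed in step 5.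

Step 5
Reactants: 9 allyl (2R)-3-[3,4-bis(allyloxy)phenyl]-2-{[(2E)-3-(3,4-dihydroxyphenyl)prop-2-enoyl]oxy}propanoate; 5 allyl (2E)-3-[3-(allyloxy)-4-hydroxyphenyl]prop-2-enoate
Product: 12 allyl (2R)-3-[3,4-bis(allyloxy)phenyl]-2-{[(2E)-3-(4-{[(1Z)-1-[(allyloxy)carbonyl]-2-[3-(allyloxy)-4-hydroxyphenyl]ethenyl]oxy}-3-hydroxyphenyl)prop-2-enoyl]oxy}propanoate, via quinone methide 10 (not isolated), via trans-benzodioxane 11 (not isolated)
Conditions: 9 (1.0 equiv), 5 (2.0 equiv), Ag2O (1.5 equiv), toluene–acetone 2:1, rt, dark, 14 h; filter (Celite), evaporate; then DBU (2.5 equiv), MeCN, rt, 2 h; aq. citric acid work-up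
Reagents that add atoms: none
Why: Proposed new method: Ag2O oxidizes both phenols to aryloxyl radicals, the semiquinone of 9 reacting at O4′ (lowest O–H bond energy, spin delocalized into the propenoate) and the radical of 5 at C8, so that O4′–C8 coupling dearomatizes the ring of 5 to quinone methide 10, which the neighbouring 3′-OH traps as benzodioxane 11 (closest known reaction: Ag2O-mediated biomimetic coupling of catechols with coniferyl alcohol, or of caffeate esters, to 1,4-benzodioxane neolignans), and DBU then reopens 11 through the same quinone methide (phenoxide-driven retro-oxa-Michael, E1cB) and removes the acidic H-8 to give the thermodynamically favoured (Z)-enol ether, erasing both transient stereocentres.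

Step 6
Reactants: 12 allyl (2R)-3-[3,4-bis(allyloxy)phenyl]-2-{[(2E)-3-(4-{[(1Z)-1-[(allyloxy)carbonyl]-2-[3-(allyloxy)-4-hydroxyphenyl]ethenyl]oxy}-3-hydroxyphenyl)prop-2-enoyl]oxy}propanoate
Product: 13 (2R)-2-{[(2E)-3-(4-{[(1Z)-1-carboxy-2-(3,4-dihydroxyphenyl)ethenyl]oxy}-3-hydroxyphenyl)prop-2-enoyl]oxy}-3-(3,4-dihydroxyphenyl)propanoic acid
Conditions: Pd(PPh3)4 (10 mol %), morpholine (15 equiv), THF, rt, 3 h, Ar, dark; aq. HCl work-up; C18 reverse-phase chromatography
Reagents that add atoms: none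
Why: Zerovalent palladium ionizes the two allyl esters and three aryl allyl ethers to π-allyl complexes that morpholine intercepts (Tsuji–Trost deallylation), conditions that leave the internal ester, both alkenes and the stereocentre untouched.

## Compound list

1 | 3,4-dihydroxybenzaldehyde | O=Cc1ccc(O)c(O)c1 | starting material
2 | 3-(allyloxy)-4-hydroxybenzaldehyde | O=Cc1ccc(O)c(OCC=C)c1 | intermediate
3 | Meldrum's acid (2,2-dimethyl-1,3-dioxane-4,6-dione) | CC1(C)OC(=O)CC(=O)O1 | starting material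
4 | allyl hydrogen malonate | OC(=O)CC(=O)OCC=C | intermediate (not isolated)
5 | allyl (2E)-3-[3-(allyloxy)-4-hydroxyphenyl]prop-2-enoate | C=CCOC(=O)/C=C/c1ccc(O)c(OCC=C)c1 | intermediate
6 | sodium (2R)-3-(3,4-dihydroxyphenyl)-2-hydroxypropanoate (sodium danshensu) | O[C@H](Cc1ccc(O)c(O)c1)C(=O)[O-].[Na+] | starting material
7 | allyl (2R)-3-[3,4-bis(allyloxy)phenyl]-2-hydroxypropanoate | O[C@H](Cc1ccc(OCC=C)c(OCC=C)c1)C(=O)OCC=C | intermediate
8 | 3-{[(2R)-1-(allyloxy)-3-[3,4-bis(allyloxy)phenyl]-1-oxopropan-2-yl]oxy}-3-oxopropanoic acid (malonate half-ester of 7) | OC(=O)CC(=O)O[C@H](Cc1ccc(OCC=C)c(OCC=C)c1)C(=O)OCC=C | intermediate (not isolated)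
9 | allyl (2R)-3-[3,4-bis(allyloxy)phenyl]-2-{[(2E)-3-(3,4-dihydroxyphenyl)prop-2-enoyl]oxy}propanoate (tri-O-allyl rosmarinate) | O=C(/C=C/c1ccc(O)c(O)c1)O[C@H](Cc1ccc(OCC=C)c(OCC=C)c1)C(=O)OCC=C | intermediate
10 | p-quinone methide: allyl (2R)-3-[3,4-bis(allyloxy)phenyl]-2-{[(2E)-3-(4-{[1-(allyloxy)-3-[3-(allyloxy)-4-oxocyclohexa-2,5-dien-1-ylidene]-1-oxopropan-2-yl]oxy}-3-hydroxyphenyl)prop-2-enoyl]oxy}propanoate (C8 epimers) | O=C1C(OCC=C)=CC(=CC(Oc2ccc(/C=C/C(=O)O[C@H](Cc3ccc(OCC=C)c(OCC=C)c3)C(=O)OCC=C)cc2O)C(=O)OCC=C)C=C1 | intermediate (not isolated)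
11 | allyl (2R)-3-[3,4-bis(allyloxy)phenyl]-2-{[(2E)-3-{trans-2-[(allyloxy)carbonyl]-3-[3-(allyloxy)-4-hydroxyphenyl]-2,3-dihydro-1,4-benzodioxin-6-yl}prop-2-enoyl]oxy}propanoate (two trans diastereomers, one drawn; any cis isomer converges) | O=C(/C=C/c1ccc2O[C@@H](C(=O)OCC=C)[C@H](c3ccc(O)c(OCC=C)c3)Oc2c1)O[C@H](Cc1ccc(OCC=C)c(OCC=C)c1)C(=O)OCC=C | intermediate (not isolated)
12 | allyl (2R)-3-[3,4-bis(allyloxy)phenyl]-2-{[(2E)-3-(4-{[(1Z)-1-[(allyloxy)carbonyl]-2-[3-(allyloxy)-4-hydroxyphenyl]ethenyl]oxy}-3-hydroxyphenyl)prop-2-enoyl]oxy}propanoate | O=C(/C=C/c1ccc(O/C(=C\c2ccc(O)c(OCC=C)c2)C(=O)OCC=C)c(O)c1)O[C@H](Cc1ccc(OCC=C)c(OCC=C)c1)C(=O)OCC=C | intermediate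
13 | (2R)-2-{[(2E)-3-(4-{[(1Z)-1-carboxy-2-(3,4-dihydroxyphenyl)ethenyl]oxy}-3-hydroxyphenyl)prop-2-enoyl]oxy}-3-(3,4-dihydroxyphenyl)propanoic acid | O=C(/C=C/c1ccc(O/C(=C\c2ccc(O)c(O)c2)C(=O)O)c(O)c1)O[C@H](Cc1ccc(O)c(O)c1)C(=O)O | target

## Step count and risks

Total steps: 6. Longest linear sequence: 4 steps (1 → 2 → 5 → 12 → 13, or 6 → 7 → 9 → 12 → 13).

**Step 5 (most likely to fail).** The cross-coupling competes with homo-dimerization of 9, with 8–5′ and 8–8′ coupling of 5, with the reversed cross-coupling (O4 of 5 onto C8 of 9) and with the 8-O-3′ regioisomer; DBU could also erode the ee of the α-acyloxy ester. The fallback sets out from 9 and returns at 13, and builds the enol ether by ionic Horner–Wadsworth–Emmons chemistry. Commercial allyl (diethoxyphosphoryl)acetate is chlorinated (NaH, N-chlorosuccinimide, THF, 0 °C) to allyl chloro(diethoxyphosphoryl)acetate F1. The more acidic 4-OH of 9 is alkylated with it (K2CO3, 1 equiv, DMF, rt) to give the aryloxyphosphonoacetate F2. Compound 1 is bis-allylated (allyl bromide, K2CO3, DMF) to 3,4-bis(allyloxy)benzaldehyde F3. Olefination of this aldehyde with the phosphonate (NaH, 2.1 equiv, THF, 0 °C to rt) gives the hexa-allyl (Z)-enol ether F4, any minor E isomer being equilibrated with a trace of iodine in daylight. The step 6 conditions then give 13.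

**Step 4.** Acylation of the hindered α-hydroxy ester by Meldrum's acid may be slow, and the amine-mediated condensation may give by-products or partial racemization. The fallback sets out from 7 and returns at 9, and uses a Wittig olefination. Compound 7 is acylated with bromoacetyl bromide (pyridine, CH2Cl2, 0 °C) to the bromoacetate F5. PPh3 (toluene, rt) converts it into the phosphonium bromide F6. Aqueous NaOH in CH2Cl2 at 0 °C gives the stabilized ylide F7, which reacts with unprotected 1 (THF, 50 °C) to give 9 as the E isomer under neutral conditions.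

**Step 6.** Five allyl groups must leave at once; the three aryl allyl ethers are the slow ones and the polyphenolic diacid is air-sensitive. The fallback sets out from 12 and returns at 13, and cleaves the ethers by isomerization and hydrolysis instead of allyl transfer. H2-activated [Ir(cod)(PMePh2)2]PF6 (THF, rt) isomerizes the three aryl allyl ethers to (E)-prop-1-enyl ethers, giving the tris(propenyl ether) F8. Dilute HCl in THF–water (rt) hydrolyses these simple enol ethers, the electron-poor α-aryloxyacrylate being far less reactive, to give the bis(allyl ester) F9. Its two allyl esters, the easy substrates, are then removed with Pd(PPh3)4 and morpholine (THF, rt) to give 13.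

Further compounds
F1 | step 5 | allyl chloro(diethoxyphosphoryl)acetate | C=CCOC(=O)C(Cl)P(=O)(OCC)OCC
F2 | step 5 | allyl (2R)-3-[3,4-bis(allyloxy)phenyl]-2-{[(2E)-3-(4-{[2-(allyloxy)-1-(diethoxyphosphoryl)-2-oxoethyl]oxy}-3-hydroxyphenyl)prop-2-enoyl]oxy}propanoate (epimers at the phosphonate carbon) | O=C(/C=C/c1ccc(OC(C(=O)OCC=C)P(=O)(OCC)OCC)c(O)c1)O[C@H](Cc1ccc(OCC=C)c(OCC=C)c1)C(=O)OCC=C
F3 | step 5 | 3,4-bis(allyloxy)benzaldehyde | O=Cc1ccc(OCC=C)c(OCC=C)c1
F4 | step 5 | allyl (2R)-3-[3,4-bis(allyloxy)phenyl]-2-{[(2E)-3-(4-{[(1Z)-1-[(allyloxy)carbonyl]-2-[3,4-bis(allyloxy)phenyl]ethenyl]oxy}-3-hydroxyphenyl)prop-2-enoyl]oxy}propanoate | O=C(/C=C/c1ccc(O/C(=C\c2ccc(OCC=C)c(OCC=C)c2)C(=O)OCC=C)c(O)c1)O[C@H](Cc1ccc(OCC=C)c(OCC=C)c1)C(=O)OCC=C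
F5 | step 4 | allyl (2R)-3-[3,4-bis(allyloxy)phenyl]-2-[(bromoacetyl)oxy]propanoate | O=C(CBr)O[C@H](Cc1ccc(OCC=C)c(OCC=C)c1)C(=O)OCC=C
F6 | step 4 | (2-{[(2R)-1-(allyloxy)-3-[3,4-bis(allyloxy)phenyl]-1-oxopropan-2-yl]oxy}-2-oxoethyl)triphenylphosphonium bromide | [Br-].O=C(C[P+](c1ccccc1)(c1ccccc1)c1ccccc1)O[C@H](Cc1ccc(OCC=C)c(OCC=C)c1)C(=O)OCC=C
F7 | step 4 | allyl (2R)-3-[3,4-bis(allyloxy)phenyl]-2-{[(triphenylphosphoranylidene)acetyl]oxy}propanoate | O=C(C=P(c1ccccc1)(c1ccccc1)c1ccccc1)O[C@H](Cc1ccc(OCC=C)c(OCC=C)c1)C(=O)OCC=C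
F8 | step 6 | allyl (2R)-3-{3,4-bis[(1E)-prop-1-enyloxy]phenyl}-2-{[(2E)-3-(4-{[(1Z)-1-[(allyloxy)carbonyl]-2-{4-hydroxy-3-[(1E)-prop-1-enyloxy]phenyl}ethenyl]oxy}-3-hydroxyphenyl)prop-2-enoyl]oxy}propanoate | O=C(/C=C/c1ccc(O/C(=C\c2ccc(O)c(O/C=C/C)c2)C(=O)OCC=C)c(O)c1)O[C@H](Cc1ccc(O/C=C/C)c(O/C=C/C)c1)C(=O)OCC=C
F9 | step 6 | allyl (2R)-2-{[(2E)-3-(4-{[(1Z)-1-[(allyloxy)carbonyl]-2-(3,4-dihydroxyphenyl)ethenyl]oxy}-3-hydroxyphenyl)prop-2-enoyl]oxy}-3-(3,4-dihydroxyphenyl)propanoate | O=C(/C=C/c1ccc(O/C(=C\c2ccc(O)c(O)c2)C(=O)OCC=C)c(O)c1)O[C@H](Cc1ccc(O)c(O)c1)C(=O)OCC=C
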